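Ring locants, the same for both benzene rings A and B: C1 bears the benzylic CH2, C2 and C3 the bromines, C4 and C5 the hydroxyls, C6 a hydrogen.
Retrosynthetic cuts: first the two C5–O bonds (each catechol becomes a C4 phenol), then one benzylic C–O bond of the central ether (two identical aldehydes), then the C1–CHO bond (2,3-dibromoanisole).
Enabling feature: in the C4 phenol, ortho carbon C3 holds bromine and para carbon C1 holds the CH2O arm, so C5 is the only ortho C–H and oxygen delivered from the phenol oxygen can land nowhere else.
Forward order: both rings are bought, none is built. The sequence is para-formylation, exchange of O-methyl for O-silyl, reductive union of two aldehydes into the ether, desilylation, then twofold ortho-oxygenation with reduction in the same flask.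
Stereochemistry: the target is achiral and has no stereocentre, so nothing has to be set.

Key step: step 6

Remark: 2,3-dibromoanisole, dichloromethyl methyl ether and IBX are taken to be purchasable.

Step 1
Reactants: 1 2,3-dibromoanisole; 2 dichloromethyl methyl ether
Product: 3 2,3-dibromo-4-methoxybenzaldehyde
Conditions: Cl2CHOMe (1.3 equiv), TiCl4 (2.2 equiv), CH2Cl2, 0 °C to rt; then ice/1 M HCl
Reagents that add atoms: dichloromethyl methyl ether, COC(Cl)Cl; water, O
Why: Rieche formylation is an electrophilic aromatic substitution in which the methoxy group, the only strong donor, steers the TiCl4-activated electrophile to its para carbon, the site that 2,3-dihaloanisoles are known to offer to acylating and formylating agents, and the aqueous quench then releases the aldehyde.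

Step 2
Reactants: 3 2,3-dibromo-4-methoxybenzaldehyde
Product: 4 2,3-dibromo-4-hydroxybenzaldehyde
Conditions: BBr3 (1.5 equiv), CH2Cl2, −78 °C to rt; then H2O
Reagents that add atoms: none
Why: BBr3 cleavage of an aryl methyl ether (Lewis acid complexation, then bromide attack at the methyl carbon) is routine for 4-methoxybenzaldehydes and leaves aryl bromides untouched, and it is placed here because the later dibenzylic ether would not survive it.

Step 3
Reactants: 4 2,3-dibromo-4-hydroxybenzaldehyde
Product: 5 4-(tert-butyldimethylsilyloxy)-2,3-dibromobenzaldehyde
Conditions: TBSCl (1.2 equiv), imidazole (2 equiv), DMF, rt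
Reagents that add atoms: tert-butyldimethylsilyl chloride, CC(C)(C)[Si](C)(C)Cl
Why: Imidazole-promoted O-silylation of an acidic phenol is fast and general, and it removes the acidic proton and the vinylogous-acid character that would hamper Lewis acid activation of the aldehyde in the next step.

Step 4
Reactants: 5 4-(tert-butyldimethylsilyloxy)-2,3-dibromobenzaldehyde (two molecules combine)
Product: 6 bis[4-(tert-butyldimethylsilyloxy)-2,3-dibromobenzyl] ether
Conditions: Et3SiH (1.2 equiv per CHO), Me3SiOSO2CF3 (10 mol %), CH2Cl2, −40 to 0 °C
Reagents that add atoms: none
Why: Silane reductive homo-etherification of an aldehyde (Lewis acid catalysed hydrosilylation, condensation with a second aldehyde to an oxocarbenium ion, hydride capture) is well known for benzaldehyde and halobenzaldehydes, joins the two halves in one operation without an alkoxide that could strip the aryl silyl ether, and should stop at the ether because the two bromines offset the donor effect of the silyloxy group and keep the product from ionising.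

Step 5
Reactants: 6 bis[4-(tert-butyldimethylsilyloxy)-2,3-dibromobenzyl] ether
Product: 7 bis(2,3-dibromo-4-hydroxybenzyl) ether
Conditions: Bu4NF (2.2 equiv), AcOH (2.5 equiv), THF, 0 °C
Reagents that add atoms: none
Why: Fluoride-induced desilylation of an aryl silyl ether, driven by the Si–F bond and the good dibromophenoxide leaving group, runs at 0 °C, and the acetic acid buffer protonates the phenoxide at once so that it cannot expel the benzylic alkoxide as a para-quinone methide.

Step 6
Reactants: 7 bis(2,3-dibromo-4-hydroxybenzyl) ether; 8 2-iodoxybenzoic acid (IBX)
Product: 10 bis(2,3-dibromo-4,5-dihydroxybenzyl) ether, via bis-ortho-quinone 9 (not isolated)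
Conditions: IBX (2.4 equiv), DMF, 0 °C to rt, dark, Ar; then aq Na2S2O4, 0 °C
Reagents that add atoms: 2-iodoxybenzoic acid (IBX), O=C1OI(=O)(O)c2ccccc12
Why: Each phenol oxygen replaces the hydroxyl ligand on the pentavalent iodine of 8, the oxo ligand is passed within this complex to the neighbouring ring carbon in a sigmatropic-type shift that lowers iodine to the trivalent state, and the rearomatised iodine-bound catechol collapses to the ortho-quinone and 2-iodobenzoic acid, so one equivalent of 8 per ring makes one C5–O bond. The closest known reaction type is the IBX ortho-oxygenation of 4-alkylphenols such as tyrosol to ortho-quinones, followed by dithionite reduction to the catechol in the same flask. No ring closes and no stereocentre arises. The step needs site selectivity, and the substrate secures it: tethered delivery reaches only ortho carbons, C3 is filled by bromine, C5 is the sole ortho C–H, and the alkylated para carbon C1 rules out a para-quinone. The two bromines make each ring a poorer nucleophile, which is met by the polar solvent DMF, a small excess of oxidant and time at room temperature, conditions under which the benzylic ether C–H bonds stay intact because IBX attacks such positions only on heating. Prompt cold reduction of 9 forestalls tautomerisation through the benzylic hydrogens to a quinone methide and leaves all four hydroxyls free, so no deprotection follows.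

Compound list
1 | 2,3-dibromoanisole | COc1cccc(Br)c1Br | starting material
2 | dichloromethyl methyl ether | COC(Cl)Cl | starting material
3 | 2,3-dibromo-4-methoxybenzaldehyde | COc1ccc(C=O)c(Br)c1Br | intermediate
4 | 2,3-dibromo-4-hydroxybenzaldehyde | O=Cc1ccc(O)c(Br)c1Br | intermediate
5 | 4-(tert-butyldimethylsilyloxy)-2,3-dibromobenzaldehyde | CC(C)(C)[Si](C)(C)Oc1ccc(C=O)c(Br)c1Br | intermediate
6 | bis[4-(tert-butyldimethylsilyloxy)-2,3-dibromobenzyl] ether | CC(C)(C)[Si](C)(C)Oc1ccc(COCc2ccc(O[Si](C)(C)C(C)(C)C)c(Br)c2Br)c(Br)c1Br | intermediate
7 | bis(2,3-dibromo-4-hydroxybenzyl) ether | Oc1ccc(COCc2ccc(O)c(Br)c2Br)c(Br)c1Br | intermediate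
8 | 2-iodoxybenzoic acid (IBX) | O=C1OI(=O)(O)c2ccccc12 | starting material
9 | 5,5'-[oxybis(methylene)]bis(3,4-dibromocyclohexa-3,5-diene-1,2-dione), the bis-ortho-quinone | O=C1C=C(COCC2=CC(=O)C(=O)C(Br)=C2Br)C(Br)=C(Br)C1=O | intermediate
10 | bis(2,3-dibromo-4,5-dihydroxybenzyl) ether | Oc1cc(COCc2cc(O)c(O)c(Br)c2Br)c(Br)c(Br)c1O | target

Total step count: 6. Longest linear sequence: 6 steps (1, 3, 4, 5, 6, 7, 10).

Steps most likely to fail

First, step 6. Oxygen transfer to the bromine-depleted rings may be slow. The ring oxidised first would then wait as a quinone and could be lost by tautomerisation, hydration or hydride abstraction from the benzylic ether before the second ring has reacted. The fallback makes the C5–O bond by aryl migration from carbon to oxygen instead of direct oxygen transfer.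
- It sets out from 7 with magnesium-mediated ortho-formylation under Casnati–Skattebøl conditions (MgCl2, Et3N, paraformaldehyde, MeCN, reflux). This reaction is well established for 2-bromophenols and is again confined to C5, and it should give bis(2,3-dibromo-5-formyl-4-hydroxybenzyl) ether F1.
- Dakin oxidation (H2O2, NaHCO3-buffered aqueous THF, 0 °C to rt) should then give bis(2,3-dibromo-5-formyloxy-4-hydroxybenzyl) ether F2.
- F2 is hydrolysed in the same flask, and the route is rejoined at 10.

Second, step 4. The Lewis acid may ionise the benzylic C–O bond of the freshly formed ether so that the silane reduces it further. Alternatively, the reaction may halt after simple hydrosilylation without condensation. The fallback builds the ether by substitution instead of reduction.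
- It sets out from 5, where NaBH4 (THF/MeOH, 0 °C) should give [4-(tert-butyldimethylsilyloxy)-2,3-dibromophenyl]methanol F3.
- Half of this material is converted by the Appel reaction (CBr4, PPh3, CH2Cl2, 0 °C) into 4-(tert-butyldimethylsilyloxy)-2,3-dibromobenzyl bromide F4.
- The two halves are joined in a Williamson-type coupling promoted by Ag2O (CH2Cl2, molecular sieves, dark). This avoids a free alkoxide and so spares the aryl silyl ethers, and it comes back to the route at 6.

Third, step 1. The doubly brominated ring may be too deactivated for the formylating electrophile, or attack ortho to the methoxy group may compete (poor site selectivity). The fallback installs the aldehyde through a carbanion instead of an electrophilic formylation.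
- It sets out from 1, where para-iodination with N-iodosuccinimide and catalytic CF3CO2H in MeCN should give 2,3-dibromo-4-iodoanisole F5, which can be purified by crystallisation.
- Iodine–magnesium exchange with iPrMgCl·LiCl (THF, −40 °C) is selective for the carbon–iodine bond and cold enough to prevent aryne formation. It should give (2,3-dibromo-4-methoxyphenyl)magnesium chloride F6.
- Quenching with DMF followed by dilute acid returns to the route at 3.

Further compounds
F1 | step 6 | bis(2,3-dibromo-5-formyl-4-hydroxybenzyl) ether | O=Cc1cc(COCc2cc(C=O)c(O)c(Br)c2Br)c(Br)c(Br)c1O
F2 | step 6 | bis(2,3-dibromo-5-formyloxy-4-hydroxybenzyl) ether | O=COc1cc(COCc2cc(OC=O)c(O)c(Br)c2Br)c(Br)c(Br)c1O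
F3 | step 4 | [4-(tert-butyldimethylsilyloxy)-2,3-dibromophenyl]methanol | CC(C)(C)[Si](C)(C)Oc1ccc(CO)c(Br)c1Br
F4 | step 4 | 4-(tert-butyldimethylsilyloxy)-2,3-dibromobenzyl bromide | CC(C)(C)[Si](C)(C)Oc1ccc(CBr)c(Br)c1Br
F5 | step 1 | 2,3-dibromo-4-iodoanisole | COc1ccc(I)c(Br)c1Br
F6 | step 1 | (2,3-dibromo-4-methoxyphenyl)magnesium chloride | COc1ccc([Mg]Cl)c(Br)c1Br
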